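## Numbering used throughout

Atom labels of the target: ring C1 (CH bearing the side chain), C2 (CH2), C3=C4 (C4 carries C15H2–O–acyl), C5 (CHOH), C6 (CH2); chain C7(=C14H2)–C8H2–C9H=C10H–C11(OH)(C13H3)–C12H2–O–acyl. These labels are used in the text; systematic names keep their own locants. Compounds 1–18 are numbered as in the steps; 18 is the target.

## Analysis of the target

- Compound 18 has a single carbocycle, a cyclohexene, with a seven-carbon chain on C1.
- The ring carries two stereocentres, C1 (S) and C5 (S). The C5 hydroxyl and the C1 side chain are 1,3-cis, so both can sit pseudo-equatorial.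
- The third stereocentre, C11 (R), is a tertiary carbinol six bonds away from C1. No element of the molecule relays configuration between the ring and C11, so C11 has to arrive in its own enantiopure building block.
- Four oxygen functions come in two pairs: the primary alcohols on C12 and C15 are isobutyrates, while the secondary allylic C5–OH and the tertiary allylic C11–OH are free.
- The sensitive groups are:
  - the skipped diene C14=C7–C8–C9=C10, whose doubly allylic C8 methylene can slip into conjugation under base, acid or metal hydrides;
  - the allylic C15 ester, which can ionise or migrate to the C5 hydroxyl;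
  - the tertiary allylic alcohol, which is acid-labile.
- The difficulty is therefore to make a 1,1-disubstituted alkene and an E-disubstituted alkene in a 1,4-relationship, late, under near-neutral conditions, with the hydroxyls and esters already differentiated.
- The strategy rests on the C14=C7–C8–C9=C10 unit being a 2-substituted 1,4-diene. This is exactly the branched product of joining a terminal alkyne (C7≡C14) to a monosubstituted alkene (C8=C9 with allylic C10–H).

## Retrosynthetic reasoning

**18 to 13 and 17 (C7–C8).** The C7–C8 bond is cut, with a hydrogen notionally moved from C14 back to C10. This gives the ring alkyne 13 and the alkenyl carbinol 17. The cut divides the molecule into two fragments of similar size, each holding its own stereocentres and its own isobutyrate. It creates both alkenes of the skipped diene in the bond-forming event, and it needs no protecting group. Cutting C8–C9 or C10–C11 instead would leave a preformed 1,4-diene or 1,4-enyne to be carried through further steps. The forward reaction, a ruthenium-catalysed alkene–alkyne coupling, must give the branched regioisomer and the E alkene, and must react only at the monosubstituted alkene.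

**17 to 16 and 12 (C12–O acyl bond).** The ester is removed to give diol 16 and acid chloride 12. The forward step only has to distinguish a primary from a tertiary hydroxyl.

**16 to 14 and 15 (C9–C10).** The bond between the vinyl unit and the CH2 next to the carbinol is cut. This gives epoxide 14 and the vinyl Grignard reagent 15. The tertiary stereocentre is then never a reaction site: it comes intact from an epoxy alcohol obtainable in either enantiomeric form. The forward step must open the epoxide at its unsubstituted terminus.

**13 to 11 and 12 (C15–O acyl bond).** The ester is again removed last in the backward sense, so that the coupling partner already carries it. The forward step must acylate the primary allylic hydroxyl and leave the secondary one free.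

**11 to 10 (C5–H).** The C5 carbinol is traced to a ketone. The forward 1,2-reduction must place the hydroxyl cis to the C1 substituent, which is the usual outcome of axial hydride delivery to a 5-substituted cyclohexenone.

**10 to 8 and 9 (C4–C15).** A hydroxymethyl group on the α-carbon of an enone is the retron of a Morita–Baylis–Hillman reaction with formaldehyde 9. This fixes C15 on C4 without any allylic oxidation, whose regiochemistry on a 1-substituted cyclohexene would be uncertain.

**8 to 7 (oxidation level at C5).** The enone is derived from allylic alcohol 7. The carbinol configuration of 7 is given up here and set again in the reduction. Compound 7 is used because its oxygen is placed regiospecifically by the chemistry below.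

**7 to 4 and 5 (C7≡C14).** The terminal alkyne carbon is removed. This gives an aldehyde, present as lactol 4 in equilibrium with hydroxy aldehyde 6, and the diazophosphonate 5. The carboxyl carbon of the starting acid thus becomes C7 directly.

**4 to 3 to 2 to 1 (C5–O, then C3=C4).** The lactol comes from lactone 3. The alkene of 3 comes from iodide 2 by elimination, and 2 comes from the chiral-pool acid 1 by iodolactonisation. The carboxyl group is used as an internal nucleophile to put oxygen on exactly the carbon that is 1,3 to C1, and the elimination can only go away from the bridgehead. An isopropenyl-bearing terpene alcohol would supply ring and C15 together, but it was not used for two reasons. It would need an epoxide-to-allylic-alcohol isomerisation in which the choice of β-hydrogen is not secured. It would also need a three-step degradation of isopropenyl to ethynyl through an epimerisable methyl ketone.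

## Alternatives that were turned down

**Alternative 1: ring construction by amine-catalysed Michael–aldol annulation.**
- Disconnection: C1–C6 and C3=C4 of the ring.
- Forward key step: tert-butyl 3-oxobutanoate A1 adds through its activated methylene to the iminium ion formed from ethyl (2E)-4-oxobut-2-enoate A2 and a diarylprolinol silyl ether. This forms C1–C6 and sets C1. The methyl ketone then condenses with the freed aldehyde (C3=C4), and acid removes the tert-butyl ester with decarboxylation. The product is ethyl (1S)-5-oxocyclohex-3-ene-1-carboxylate A3.
- For: two achiral bulk chemicals and one catalytic operation give the cyclohexenone. A3 is the ester congener of enone 8, so the hydroxymethylation and reduction of steps 6 and 7 would transfer.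
- Where it is stronger: on ring construction alone it is shorter than steps 1–5 of the chosen route, and it uses no stoichiometric iodine.
- Against: C1 of A3 is α to the ester and stays enolisable through the amine and hydride steps that follow. Its enantiopurity depends on the catalyst. The ester must still be converted into C7, which means reduction and homologation in the presence of the diol, hence protection. The disconnection says nothing about C7–C8, the E alkene or C11.
- Comparison: the chosen route draws C1 from an enantiopure acid whose carboxyl carbon becomes C7 through the lactol. After step 4, C1 is no longer next to a carbonyl. The chain with both alkenes is added in a single last step.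

**Alternative 2: rhodium-catalysed asymmetric conjugate alkenylation.**
- Disconnection: C1–C7.
- Forward key step: cyclohex-2-en-1-one A4 and the complete side chain as its C7 pinacol boronate A5 (4,4,5,5-tetramethyl-2-{(4E)-5-[(4R)-2,2,4-trimethyl-1,3-dioxolan-4-yl]penta-1,4-dien-2-yl}-1,3,2-dioxaborolane) combine under a monovalent rhodium–chiral bisphosphine catalyst in aqueous base. The product is (3S)-3-{(4E)-5-[(4R)-2,2,4-trimethyl-1,3-dioxolan-4-yl]penta-1,4-dien-2-yl}cyclohexan-1-one A6, with C1 set by the ligand.
- Where it is stronger: C1 is set by a catalyst, either enantiomer is available, and no chiral-pool ring is needed. The union is convergent.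
- Against: A5 already contains the skipped diene, so its own synthesis still needs a C7–C8 construction; the problem is moved, not solved. A 1-substituted alkenyl boron reagent transfers slowly and protodeboronates easily. After the addition, the ring of A6 is a bare cyclohexanone. The C3=C4 unsaturation must be introduced on the side of the carbonyl remote from C1, and a 3-substituted cyclohexanone offers little regiocontrol in enolisation. Hydroxymethylation, reduction, acetonide removal and two selective acylations then follow, all with the isomerisation-prone 1,4-diene present.
- Comparison: the chosen route finishes the ring before the union and forms the diene last, under neutral conditions.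

**Alternative 3: catalytic asymmetric alkynylation of a pyruvate.**
- Disconnection: C10–C11.
- Forward key step: the terminal alkyne of the bis-silylated ring 1,4-enyne A7 (tert-butyl({(1S,5S)-2-({[tert-butyl(dimethyl)silyl]oxy}methyl)-5-(pent-1-en-4-yn-2-yl)cyclohex-2-en-1-yl}oxy)dimethylsilane) adds to methyl 2-oxopropanoate A8 under a divalent zinc salt, a tertiary amine and a chiral amino alcohol. The product is methyl (2R)-6-[(1S,5S)-5-{[tert-butyl(dimethyl)silyl]oxy}-4-({[tert-butyl(dimethyl)silyl]oxy}methyl)cyclohex-3-en-1-yl]-2-hydroxy-2-methylhept-6-en-3-ynoate A9.
- Where it is stronger: C11 is made by reagent control from an achiral keto ester, with no chiral-pool epoxide. After reduction, the two primary alcohols could take the same acyl group in one operation.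
- Against: this type of zinc acetylide addition is far more reliable for aldehydes than for ketones, and A8 is enolisable. The C8 methylene of A7 is both propargylic and allylic and can isomerise to an allene or conjugated enyne under amine and Lewis acid. A7 needs its own C7–C8 construction and two silyl groups. After the key step come a trans-selective alkyne reduction, ester reduction, desilylation and selective acylation.
- Comparison: the chosen route obtains the E alkene, the 1,1-disubstituted alkene and the C7–C8 bond in one redox-neutral step, on unprotected fragments, with no steps after it.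

Key step: step 11

Remark on the chemistry: lactol 4 is taken as the mixture of its two C7 epimers, and compounds 1, 5, 9, 12, 14 and 15 are taken as purchased.

## Route

Step 1
Reactants: 1 (S)-cyclohex-3-ene-1-carboxylic acid
Product: 2 (1S,4S,5S)-4-iodo-6-oxabicyclo[3.2.1]octan-7-one
Conditions: I2, KI, NaHCO3, H2O, 0 °C to rt, dark
Reagents that add atoms: iodine (I2), II
Why: Iodolactonisation: the carboxylate opens the iodonium ion at the nearer alkene carbon (the later C5) in a 5-exo, anti fashion, the kinetically preferred γ-lactone mode for this acid. The tether forces the new C–O bond cis to C7 and the iodine trans to oxygen, so both new stereocentres are set by C1.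

Step 2
Reactants: 2 (1S,4S,5S)-4-iodo-6-oxabicyclo[3.2.1]octan-7-one
Product: 3 (1S,5S)-6-oxabicyclo[3.2.1]oct-3-en-7-one
Conditions: 1,8-diazabicyclo[5.4.0]undec-7-ene (DBU), toluene, 90 °C
Reagents that add atoms: none
Why: E2 dehydroiodination with an amidine base: the axial iodide has an antiperiplanar hydrogen on C3 only, and elimination towards the bridgehead C5 is ruled out by Bredt strain, so the C3=C4 alkene should form cleanly. C1 is a bridgehead next to the lactone carbonyl and cannot enolise.

Step 3
Reactants: 3 (1S,5S)-6-oxabicyclo[3.2.1]oct-3-en-7-one
Product: 4 (1S,5S)-6-oxabicyclo[3.2.1]oct-3-en-7-ol (both C7 epimers)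
Conditions: i-Bu2AlH (1.1 equiv), CH2Cl2, −78 °C; aq. KNaC4H4O6 work-up
Reagents that add atoms: none
Why: Partial reduction of a lactone to the lactol; the tetrahedral aluminium alkoxide of the bridged lactone is stable at −78 °C and collapses only on work-up, which prevents over-reduction. The allylic C5–O bond and both stereocentres are untouched.

Step 4
Reactants: 4 (1S,5S)-6-oxabicyclo[3.2.1]oct-3-en-7-ol; 5 dimethyl (1-diazo-2-oxopropyl)phosphonate (Ohira–Bestmann reagent)
Product: 7 (1S,5S)-5-ethynylcyclohex-2-en-1-ol, via (1S,5S)-5-hydroxycyclohex-3-ene-1-carbaldehyde 6 (not isolated)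
Conditions: K2CO3, MeOH, 0 °C to rt
Reagents that add atoms: none
Why: Seyferth–Gilbert homologation in the Ohira–Bestmann variant: methoxide cleaves the acetyl group of 5, the diazomethylphosphonate anion olefinates the open-chain aldehyde 6 (Horner–Wadsworth–Emmons), and loss of N2 with a 1,2-hydrogen shift gives the alkyne, so the former carboxyl carbon becomes C7 and the reagent supplies C14. The cis-1,3 arrangement can place both substituents pseudo-equatorial and is the more stable C1 epimer, so the mild carbonate base should not erode C1.

Step 5
Reactants: 7 (1S,5S)-5-ethynylcyclohex-2-en-1-ol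
Product: 8 (5S)-5-ethynylcyclohex-2-en-1-one
Conditions: MnO2 (activated, excess), CH2Cl2, rt
Reagents that add atoms: none
Why: Oxidation of a secondary allylic alcohol with activated MnO2, which leaves the terminal alkyne and the C1 centre alone. The C5 carbinol centre is given up on purpose, because the enone is needed to functionalise C4; it is set again in step 7.

Step 6
Reactants: 8 (5S)-5-ethynylcyclohex-2-en-1-one; 9 formaldehyde (37% in water)
Product: 10 (5S)-5-ethynyl-2-(hydroxymethyl)cyclohex-2-en-1-one
Conditions: 4-(dimethylamino)pyridine (20 mol %), THF/H2O, rt
Reagents that add atoms: none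
Why: Morita–Baylis–Hillman reaction: the pyridine catalyst adds to C3, the resulting enolate adds through C4 to formaldehyde, and loss of the catalyst restores the enone with C15 in place. The only stereocentre, C1, is not α to the carbonyl and is not affected.

Step 7
Reactants: 10 (5S)-5-ethynyl-2-(hydroxymethyl)cyclohex-2-en-1-one
Product: 11 (1S,5S)-5-ethynyl-2-(hydroxymethyl)cyclohex-2-en-1-ol
Conditions: NaBH4, CeCl3·7H2O, MeOH, −78 °C
Reagents that add atoms: none
Why: Luche reduction: the cerium-modified borohydride adds 1,2 to the enone. Axial hydride attack on the half-chair that keeps the C1 ethynyl group pseudo-equatorial gives the pseudo-equatorial C5 alcohol cis to C1, the same 1,3-induction that turns 5-substituted cyclohexenones into cis allylic alcohols.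

Step 8
Reactants: 11 (1S,5S)-5-ethynyl-2-(hydroxymethyl)cyclohex-2-en-1-ol; 12 2-methylpropanoyl chloride (isobutyryl chloride)
Product: 13 [(4S,6S)-4-ethynyl-6-hydroxycyclohex-1-en-1-yl]methyl 2-methylpropanoate
Conditions: 2,4,6-trimethylpyridine, CH2Cl2, −40 to 0 °C
Reagents that add atoms: none
Why: Acylation of the primary allylic alcohol in preference to the secondary allylic alcohol, which is flanked by the ring and the C4 substituent; a branched acyl chloride with a hindered pyridine base at low temperature maximises this difference.

Step 9
Reactants: 14 [(2S)-2-methyloxiran-2-yl]methanol ((S)-2-methylglycidol); 15 vinylmagnesium bromide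
Product: 16 (2R)-2-methylpent-4-ene-1,2-diol
Conditions: CH2=CHMgBr (2.5 equiv), CuI (10 mol %), THF, −40 to 0 °C; aq. NH4Cl work-up
Reagents that add atoms: none
Why: Copper-catalysed opening of the epoxide by the Grignard reagent at the unsubstituted CH2 terminus (SN2); one equivalent of 15 is spent on the hydroxyl proton, and low temperature with CuI keeps Lewis-acid rearrangement of the epoxide in check. The quaternary carbinol carbon is not a reaction site, so its configuration is retained and only the descriptor changes from S to R through the priority rules; this fixes C11.

Step 10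
Reactants: 16 (2R)-2-methylpent-4-ene-1,2-diol; 12 2-methylpropanoyl chloride
Product: 17 (2R)-2-hydroxy-2-methylpent-4-en-1-yl 2-methylpropanoate
Conditions: 2,4,6-trimethylpyridine, CH2Cl2, −40 to 0 °C
Reagents that add atoms: none
Why: Acylation of the primary hydroxyl; the tertiary hydroxyl on C11 does not react with an acid chloride under a pyridine-type base at or below 0 °C.

Step 11
Reactants: 13 [(4S,6S)-4-ethynyl-6-hydroxycyclohex-1-en-1-yl]methyl 2-methylpropanoate; 17 (2R)-2-hydroxy-2-methylpent-4-en-1-yl 2-methylpropanoate (1.5 equiv)
Product: 18 [(4S,6S)-6-hydroxy-4-[(4E,6R)-6-hydroxy-6-methyl-7-(2-methylpropanoyloxy)hepta-1,4-dien-2-yl]cyclohex-1-en-1-yl]methyl 2-methylpropanoate (target)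
Conditions: [CpRu(MeCN)3]PF6 (10 mol %), acetone, rt
Reagents that add atoms: none
Why: Formal Alder-ene reaction: the cationic divalent ruthenium centre, once its nitrile ligands are displaced, binds the alkyne of 13 and the monosubstituted alkene of 17 and undergoes oxidative cyclisation to a ruthenacyclopentene of tetravalent ruthenium in which C7 is bonded to C8 and the metal to C14 and C9. β-Hydride elimination of a C10 hydrogen followed by C14–H reductive elimination releases the C7=C14 methylene and the C9=C10 alkene and returns divalent ruthenium. The closest known reaction type is the intermolecular coupling of terminal alkynes with terminal alkenes under [CpRu(MeCN)3]PF6 to give 2-substituted 1,4-dienes. No ring is closed and no stereocentre is created; C1, C5 and C11 are untouched because no bond to them takes part in the cycle. The step needs branched regiochemistry, which follows from the preference of the metallacycle to carry the alkyne substituent on the carbon remote from the metal; C1 is a secondary, not a quaternary, propargylic carbon and should leave this preference intact. It needs E geometry at C9=C10, which follows from the β-hydride elimination conformer that turns the C11 substituent away from the metallacycle. It needs chemoselectivity among the alkenes, which is secured because only monosubstituted alkenes enter the cycle, so the ring C3=C4 alkene and the two alkenes of the product stay out. Hydroxyl groups and esters are compatible with this neutral, room-temperature catalysis, which is why both partners can carry their final functionality.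

## Compound list

1 | (S)-cyclohex-3-ene-1-carboxylic acid | OC(=O)[C@@H]1CC=CCC1 | starting material
2 | (1S,4S,5S)-4-iodo-6-oxabicyclo[3.2.1]octan-7-one | O=C1O[C@H]2C[C@@H]1CC[C@@H]2I | intermediate
3 | (1S,5S)-6-oxabicyclo[3.2.1]oct-3-en-7-one | O=C1O[C@H]2C[C@@H]1CC=C2 | intermediate
4 | (1S,5S)-6-oxabicyclo[3.2.1]oct-3-en-7-ol (both C7 epimers) | OC1O[C@H]2C[C@@H]1CC=C2 | intermediate
5 | dimethyl (1-diazo-2-oxopropyl)phosphonate | CC(=O)C(=[N+]=[N-])P(=O)(OC)OC | starting material
6 | (1S,5S)-5-hydroxycyclohex-3-ene-1-carbaldehyde | O=C[C@H]1CC=C[C@@H](O)C1 | intermediate
7 | (1S,5S)-5-ethynylcyclohex-2-en-1-ol | C#C[C@H]1CC=C[C@@H](O)C1 | intermediate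
8 | (5S)-5-ethynylcyclohex-2-en-1-one | C#C[C@H]1CC=CC(=O)C1 | intermediate
9 | formaldehyde | C=O | starting material
10 | (5S)-5-ethynyl-2-(hydroxymethyl)cyclohex-2-en-1-one | C#C[C@H]1CC=C(CO)C(=O)C1 | intermediate
11 | (1S,5S)-5-ethynyl-2-(hydroxymethyl)cyclohex-2-en-1-ol | C#C[C@H]1CC=C(CO)[C@@H](O)C1 | intermediate
12 | 2-methylpropanoyl chloride | CC(C)C(=O)Cl | starting material
13 | [(4S,6S)-4-ethynyl-6-hydroxycyclohex-1-en-1-yl]methyl 2-methylpropanoate | C#C[C@H]1CC=C(COC(=O)C(C)C)[C@@H](O)C1 | intermediate
14 | [(2S)-2-methyloxiran-2-yl]methanol | C[C@]1(CO)CO1 | starting material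
15 | vinylmagnesium bromide | C=C[Mg]Br | starting material
16 | (2R)-2-methylpent-4-ene-1,2-diol | C=CC[C@@](C)(O)CO | intermediate
17 | (2R)-2-hydroxy-2-methylpent-4-en-1-yl 2-methylpropanoate | C=CC[C@@](C)(O)COC(=O)C(C)C | intermediate
18 | [(4S,6S)-6-hydroxy-4-[(4E,6R)-6-hydroxy-6-methyl-7-(2-methylpropanoyloxy)hepta-1,4-dien-2-yl]cyclohex-1-en-1-yl]methyl 2-methylpropanoate | C=C(C/C=C/[C@@](C)(O)COC(=O)C(C)C)[C@H]1CC=C(COC(=O)C(C)C)[C@@H](O)C1 | target

## Step count and least certain steps

Total step count: 11. Longest linear sequence: 9 steps (steps 1 to 8, then step 11).

**Step 11 (key step).**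
- What may go wrong: loss of branched regioselectivity, because the propargylic carbon C1 is a ring methine and may push the metallacycle towards the linear isomer. The cationic ruthenium may also be held back by the C5 hydroxyl or may ionise the allylic C15 ester. β-Hydride elimination next to the quaternary C11 may be slow, so that alkyne self-coupling takes over.
- Fallback: it sets out from 13 and 14 and comes back at 18.
  - Alkyne 13 is treated with allyl bromide and indium powder in THF (Markovnikov allylindation of a terminal alkyne, then protonolysis). This gives [(4S,6S)-6-hydroxy-4-(penta-1,4-dien-2-yl)cyclohex-1-en-1-yl]methyl 2-methylpropanoate F1, which already holds C7=C14 and C8.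
  - Epoxide 14 is homologated with dimethylsulfonium methylide (Me3S+ I−, n-BuLi, THF) to (2R)-2-methylbut-3-ene-1,2-diol F2. Acylation with 12 as in step 10 gives (2R)-2-hydroxy-2-methylbut-3-en-1-yl 2-methylpropanoate F3.
  - Cross-metathesis of the monosubstituted alkene of F1 with excess F3 forms the E C9=C10 alkene and gives 18. The catalyst is the second-generation Hoveyda–Grubbs catalyst, RuCl2(H2IMes)(=CH–C6H4-2-OiPr), in CH2Cl2 at 40 °C.

**Step 7.**
- What may go wrong: poor facial selectivity. The ethynyl group is small, so the half-chair with this group pseudo-axial is populated and hydride attack on it leads to the trans diol.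
- Fallback: it sets out from 10 and comes back at 11, replacing substrate control by catalyst control.
  - The primary hydroxyl of 10 is silylated (t-BuMe2SiCl, imidazole, CH2Cl2) to (5S)-2-({[tert-butyl(dimethyl)silyl]oxy}methyl)-5-ethynylcyclohex-2-en-1-one F4.
  - Corey–Bakshi–Shibata reduction follows, with BH3·SMe2 and (3aR)-1-methyl-3,3-diphenyltetrahydro-1H,3H-pyrrolo[1,2-c][1,3,2]oxazaborole. This enantiomer is the one expected to deliver hydride to the face that gives the 1S carbinol. The product is (1S,5S)-2-({[tert-butyl(dimethyl)silyl]oxy}methyl)-5-ethynylcyclohex-2-en-1-ol F5.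
  - Bu4NF in THF removes the silyl group and gives 11.

**Step 4.**
- What may go wrong: slow opening of the bridged lactol under carbonate in methanol, so that the diazophosphonate decomposes first; partial epimerisation at C1 through the enolisable aldehyde 6 is also possible.
- Fallback: it sets out from 4 and comes back at 7.
  - Lactol 4 is olefinated with the ylide from (chloromethyl)triphenylphosphonium chloride and KN(SiMe3)2 (THF, −78 °C to rt; Wittig reaction under aprotic conditions). This gives (1S,5S)-5-(2-chloroethenyl)cyclohex-2-en-1-ol F6 as an E/Z mixture.
  - Excess LiN(i-Pr)2 in THF then eliminates hydrogen chloride and gives 7 after protonation.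

**Step 6.**
- What may go wrong: stalling of the amine-catalysed cycle on the 5-substituted enone, and further reaction of the product with formaldehyde (ether formation or a second hydroxymethylation).
- Fallback: it sets out from 8 and comes back at 10, using a stoichiometric conjugate addition–aldol sequence.
  - Me2AlSPh (from AlMe3 and benzenethiol) adds to C3 of 8 in CH2Cl2 at −78 °C. The aluminium enolate is trapped with gaseous formaldehyde 9 to give (5R)-5-ethynyl-2-(hydroxymethyl)-3-(phenylsulfanyl)cyclohexan-1-one F7.
  - NaIO4 in aqueous methanol gives the sulfoxide (5R)-5-ethynyl-2-(hydroxymethyl)-3-(phenylsulfinyl)cyclohexan-1-one F8.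
  - Warming F8 in toluene causes syn elimination towards the acidic C4 hydrogen and gives 10.

## Further compounds

F1 | step 11 | [(4S,6S)-6-hydroxy-4-(penta-1,4-dien-2-yl)cyclohex-1-en-1-yl]methyl 2-methylpropanoate | C=CCC(=C)[C@H]1CC=C(COC(=O)C(C)C)[C@@H](O)C1
F2 | step 11 | (2R)-2-methylbut-3-ene-1,2-diol | C=C[C@@](C)(O)CO
F3 | step 11 | (2R)-2-hydroxy-2-methylbut-3-en-1-yl 2-methylpropanoate | C=C[C@@](C)(O)COC(=O)C(C)C
F4 | step 7 | (5S)-2-({[tert-butyl(dimethyl)silyl]oxy}methyl)-5-ethynylcyclohex-2-en-1-one | C#C[C@H]1CC=C(CO[Si](C)(C)C(C)(C)C)C(=O)C1
F5 | step 7 | (1S,5S)-2-({[tert-butyl(dimethyl)silyl]oxy}methyl)-5-ethynylcyclohex-2-en-1-ol | C#C[C@H]1CC=C(CO[Si](C)(C)C(C)(C)C)[C@@H](O)C1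
F6 | step 4 | (1S,5S)-5-(2-chloroethenyl)cyclohex-2-en-1-ol (E/Z mixture) | ClC=C[C@H]1CC=C[C@@H](O)C1
F7 | step 6 | (5R)-5-ethynyl-2-(hydroxymethyl)-3-(phenylsulfanyl)cyclohexan-1-one (diastereomer mixture at C2 and C3) | C#C[C@H]1CC(Sc2ccccc2)C(CO)C(=O)C1
F8 | step 6 | (5R)-5-ethynyl-2-(hydroxymethyl)-3-(phenylsulfinyl)cyclohexan-1-one (diastereomer mixture) | C#C[C@H]1CC(S(=O)c2ccccc2)C(CO)C(=O)C1
A1 | alternative 1 | tert-butyl 3-oxobutanoate | CC(=O)CC(=O)OC(C)(C)C
A2 | alternative 1 | ethyl (2E)-4-oxobut-2-enoate | CCOC(=O)/C=C/C=O
A3 | alternative 1 | ethyl (1S)-5-oxocyclohex-3-ene-1-carboxylate | CCOC(=O)[C@H]1CC=CC(=O)C1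
A4 | alternative 2 | cyclohex-2-en-1-one | O=C1C=CCCC1
A5 | alternative 2 | 4,4,5,5-tetramethyl-2-{(4E)-5-[(4R)-2,2,4-trimethyl-1,3-dioxolan-4-yl]penta-1,4-dien-2-yl}-1,3,2-dioxaborolane | C=C(C/C=C/[C@]1(C)COC(C)(C)O1)B1OC(C)(C)C(C)(C)O1
A6 | alternative 2 | (3S)-3-{(4E)-5-[(4R)-2,2,4-trimethyl-1,3-dioxolan-4-yl]penta-1,4-dien-2-yl}cyclohexan-1-one | C=C(C/C=C/[C@]2(C)COC(C)(C)O2)[C@H]1CCCC(=O)C1
A7 | alternative 3 | tert-butyl({(1S,5S)-2-({[tert-butyl(dimethyl)silyl]oxy}methyl)-5-(pent-1-en-4-yn-2-yl)cyclohex-2-en-1-yl}oxy)dimethylsilane | C=C(CC#C)[C@H]1CC=C(CO[Si](C)(C)C(C)(C)C)[C@@H](O[Si](C)(C)C(C)(C)C)C1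
A8 | alternative 3 | methyl 2-oxopropanoate | CC(=O)C(=O)OC
A9 | alternative 3 | methyl (2R)-6-[(1S,5S)-5-{[tert-butyl(dimethyl)silyl]oxy}-4-({[tert-butyl(dimethyl)silyl]oxy}methyl)cyclohex-3-en-1-yl]-2-hydroxy-2-methylhept-6-en-3-ynoate | C=C(CC#C[C@@](C)(O)C(=O)OC)[C@H]1CC=C(CO[Si](C)(C)C(C)(C)C)[C@@H](O[Si](C)(C)C(C)(C)C)C1
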